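## Retrosynthetic overview
- The C17 carboxyl comes from the C17 methyl of the Δ7 diene ester. Two C–O bonds are made in one pot: allylic oxidation, then chlorite oxidation.
- The Δ7 alkene comes from the exocyclic Δ8(17) alkene, which comes from the 8α tertiary alcohol by dehydration followed by a one-position alkene shift.
- Key disconnection: the C15–O bond of the allylic isobutyrate, made from (−)-sclareol and isobutyric acid. Oxygen leaves C13 as the ester oxygen arrives at C15, and this step also fixes the 13E alkene.
- No ring is formed and no C–C bond is made. Rings A and B and the centres C5, C9 and C10 come intact from sclareol, a bulk fragrance feedstock.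

The tBu-PyOx enantiomer is chosen to steer palladium to the Si face of C14 in sclareol. The 13E/13Z ratio of the first run identifies the matched ligand.

## Route

Step 1
Reactants: 1 (−)-sclareol, (13R)-labd-14-ene-8α,13-diol; 2 isobutyric acid
Product: 3 (13E)-8α-hydroxylabd-13-en-15-yl isobutyrate
Conditions: Pd(O2CiPr)2 (5 mol %, made beforehand from Pd(OAc)2 and iPrCO2H, AcOH stripped off), tBu-PyOx (6 mol %, using the enantiomer that gives the 13E ester), 2 (5 equiv), 1,4-benzoquinone (10 mol %), 3 Å MS, toluene, 40 °C; AgNO3–SiO2 chromatography removes residual 13Z ester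
Reagents that add atoms: isobutyric acid (2), CC(C)C(=O)O
Why: Proposed new method: this is a dehydrative, allyl-transposing (SN2′) esterification of a free tertiary vinyl carbinol under divalent palladium catalysis, in which the ligand-bound palladium carboxylate binds the vinyl group, isobutyrate adds to terminal C15 (C14 is shielded by quaternary C13 and is the disfavoured site next to an allylic oxygen, as in aldehyde-selective Wacker oxidations), and the C14–Pd bond then expels the acid-activated 13-OH by anti β-hydroxide elimination, giving water, the C13=C14 bond and divalent palladium again, so there is no redox change and no free allyl cation (hence no closure by the 8-OH to manoyl oxide); because C13 is a fixed (R) centre and the elimination is stereospecific, the alkene face that carries palladium decides the geometry (Pd on the Si face of C14 puts C12 anti to C15 and gives 13E), so the chiral ligand turns face selection into E selectivity where achiral catalysts only sense CH3 against CH2R, and the trisubstituted product alkene binds palladium too weakly to re-enter; the closest known reaction types are the PdCl2(MeCN)2-catalysed [3,3]-rearrangement of allylic esters, the Pd(OCOCF3)2-catalysed 1,3-isomerisation of tertiary allylic alcohols in water, and the SN2′ esterification of allylic trichloroacetimidates with carboxylic acids under divalent palladium catalysis.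

Step 2
Reactants: 3 (13E)-8α-hydroxylabd-13-en-15-yl isobutyrate
Product: 5 (13E)-labda-8(17),13-dien-15-yl isobutyrate, via chlorosulfite 4 (not isolated)
Conditions: SOCl2 (1.5 equiv), pyridine (10 equiv), CH2Cl2, −78 °C, 1 h
Reagents that add atoms: none
Why: This is chlorosulfite formation followed by pyridine-induced E2 elimination, in which the equatorial 8α leaving group has no antiperiplanar ring hydrogen, so a hydrogen of the freely rotating axial C17 methyl is lost and the exocyclic alkene dominates (the Δ7 isomer formed alongside is the next product anyway), while the cold basic medium spares the allylic ester and touches no retained stereocenter.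

Step 3
Reactants: 5 (13E)-labda-8(17),13-dien-15-yl isobutyrate
Product: 6 (13E)-labda-7,13-dien-15-yl isobutyrate
Conditions: chloro[N,N′-bis(3,5-di-tert-butylsalicylidene)-1,1,2,2-tetramethylethylenediaminato]cobalt (3 mol %), PhSiH3 (10 mol %), benzene, 23 °C; AgNO3–SiO2 chromatography removes any Δ8(9) isomer
Reagents that add atoms: none
Why: This is a metal-hydride hydrogen-atom-transfer olefin isomerisation, in which the cobalt hydride delivers H only to the unhindered C17 methylene (the trisubstituted, ester-deactivated Δ13 alkene reacts far more slowly) and the tertiary C8 radical returns its axial 7α-H to divalent cobalt rather than the shielded tertiary 9-H, so the Δ7 alkene forms while C9 and the 13E geometry are kept.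

Step 4
Reactants: 6 (13E)-labda-7,13-dien-15-yl isobutyrate
Product: 9 (5S,9R,10S,13E)-15-isobutyryloxylabda-7,13-dien-17-oic acid (target), via allylic alcohol 7 (not isolated), via enal 8 (not isolated)
Conditions: SeO2 (2 equiv), 1,4-dioxane, 80 °C, 3 h; cool, filter through diatomaceous earth; then tBuOH–H2O, 2-methyl-2-butene (20 equiv), NaH2PO4 (6 equiv), NaClO2 (5 equiv), 0 °C to 23 °C
Reagents that add atoms: selenium dioxide, O=[Se]=O; sodium chlorite, [Na+].[O-]Cl=O
Why: The Riley oxidation (ene reaction, then [2,3]-shift) attacks the electron-richer Δ7 alkene at the methyl on its more substituted end, just as geranyl acetate is oxidised only at its remote alkene, and the Pinnick chlorite oxidation of the crude enal gives the acid without touching the alkenes, the ester or any stereocenter.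

## Compound list
1 | (−)-sclareol, (13R)-labd-14-ene-8α,13-diol (5α-H, 9α-H, 10β-CH3, 8α-OH) | C=C[C@](C)(O)CC[C@H]1[C@](C)(O)CC[C@H]2C(C)(C)CCC[C@]12C | starting material
2 | isobutyric acid (2-methylpropanoic acid) | CC(C)C(=O)O | starting material
3 | (13E)-8α-hydroxylabd-13-en-15-yl isobutyrate | C/C(=C\COC(=O)C(C)C)CC[C@H]1[C@](C)(O)CC[C@H]2C(C)(C)CCC[C@]12C | intermediate
4 | (13E)-8α-(chlorosulfinyloxy)labd-13-en-15-yl isobutyrate, not isolated | C/C(=C\COC(=O)C(C)C)CC[C@H]1[C@](C)(OS(=O)Cl)CC[C@H]2C(C)(C)CCC[C@]12C | intermediate
5 | (13E)-labda-8(17),13-dien-15-yl isobutyrate (exocyclic methylene on ring B) | C/C(=C\COC(=O)C(C)C)CC[C@H]1C(=C)CC[C@H]2C(C)(C)CCC[C@]12C | intermediate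
6 | (13E)-labda-7,13-dien-15-yl isobutyrate | C/C(=C\COC(=O)C(C)C)CC[C@H]1C(C)=CC[C@H]2C(C)(C)CCC[C@]12C | intermediate
7 | (13E)-17-hydroxylabda-7,13-dien-15-yl isobutyrate, not isolated | C/C(=C\COC(=O)C(C)C)CC[C@H]1C(CO)=CC[C@H]2C(C)(C)CCC[C@]12C | intermediate
8 | (13E)-17-oxolabda-7,13-dien-15-yl isobutyrate, not isolated | C/C(=C\COC(=O)C(C)C)CC[C@H]1C(C=O)=CC[C@H]2C(C)(C)CCC[C@]12C | intermediate
9 | (5S,9R,10S,13E)-15-isobutyryloxylabda-7,13-dien-17-oic acid | C/C(=C\COC(=O)C(C)C)CC[C@H]1C(C(=O)O)=CC[C@H]2C(C)(C)CCC[C@]12C | target

## Step count and weak points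
Total step count: 4. Step 4 runs two oxidation stages in one pot.
Longest linear sequence: 4 (1 → 3 → 5 → 6 → 9).

**Step 1 (the proposed new step).**
- Risks:
  - β-Hydride elimination may drain the catalyst to zerovalent palladium.
  - Water may compete as the nucleophile.
  - Trace acid may close 1 to manoyl oxide.
  - Face control by the ligand may be too weak, giving an E/Z mixture.
- The fallback uses known chemistry. It sets out from 1 and comes back at 3. AcCl and N,N-dimethylaniline in CH2Cl2 acetylate both tertiary hydroxyls to give sclareol diacetate F1. PdCl2(MeCN)2 (5 mol %) in THF moves the allylic acetate by [3,3]-sigmatropic rearrangement to (13E)-labd-13-ene-8α,15-diyl diacetate F2, with about 4:1 E/Z expected. LiAlH4 in Et2O frees (13E)-labd-13-ene-8α,15-diol F3, which is cleared of the Z isomer by recrystallisation or on AgNO3–SiO2. Isobutyryl chloride and pyridine at 0 °C then acylate only the primary hydroxyl, giving 3.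

**Step 3.**
- Risks:
  - The C8 radical may close 6-endo onto the Δ13 alkene.
  - It may lose the 9-H to give the Δ8(9) alkene.
  - Slow hydrogen-atom transfer to Δ13 may erode the E geometry.
- The fallback leaves the exocyclic alkene in place. It sets out from 5 and comes back at 8. SeO2 (0.3 equiv) and tBuOOH in CH2Cl2 hydroxylate the axial allylic position to give (13E)-7α-hydroxylabda-8(17),13-dien-15-yl isobutyrate F4. PBr3 in Et2O at 0 °C converts it with allylic shift into (13E)-17-bromolabda-7,13-dien-15-yl isobutyrate F5. N-Methylmorpholine N-oxide in MeCN oxidises this primary allylic bromide to enal 8, which enters the chlorite stage of step 4.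

**Step 4.**
- Risks:
  - Over-oxidation at C9 may give the 9α-hydroxy enal.
  - C12 in the side chain may be attacked at 80 °C.
  - Selenium residues may consume chlorite.
- The fallback makes the C17–O bond by hydroboration instead of allylic oxidation. It sets out from 5 and comes back at 8. 9-BBN in THF adds only to the exocyclic methylene, from the α face, to give (13E)-17-(9-borabicyclo[3.3.1]nonan-9-yl)-8α-H-labd-13-en-15-yl isobutyrate F6. NaBO3·4H2O gives (13E)-17-hydroxy-8α-H-labd-13-en-15-yl isobutyrate F7. Dess–Martin periodinane gives (13E)-17-oxo-8α-H-labd-13-en-15-yl isobutyrate F8. IBX in DMSO at 70 °C dehydrogenates F8 toward the less hindered C7 to give enal 8, which is then treated with chlorite as in step 4.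

## Further compounds
F1 | step 1 | sclareol diacetate, (13R)-labd-14-ene-8α,13-diyl diacetate | C=C[C@](C)(OC(C)=O)CC[C@H]1[C@](C)(OC(C)=O)CC[C@H]2C(C)(C)CCC[C@]12C
F2 | step 1 | (13E)-labd-13-ene-8α,15-diyl diacetate | C/C(=C\COC(C)=O)CC[C@H]1[C@](C)(OC(C)=O)CC[C@H]2C(C)(C)CCC[C@]12C
F3 | step 1 | (13E)-labd-13-ene-8α,15-diol | C/C(=C\CO)CC[C@H]1[C@](C)(O)CC[C@H]2C(C)(C)CCC[C@]12C
F4 | step 3 | (13E)-7α-hydroxylabda-8(17),13-dien-15-yl isobutyrate | C/C(=C\COC(=O)C(C)C)CC[C@H]1C(=C)[C@H](O)C[C@H]2C(C)(C)CCC[C@]12C
F5 | step 3 | (13E)-17-bromolabda-7,13-dien-15-yl isobutyrate | C/C(=C\COC(=O)C(C)C)CC[C@H]1C(CBr)=CC[C@H]2C(C)(C)CCC[C@]12C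
F6 | step 4 | (13E)-17-(9-borabicyclo[3.3.1]nonan-9-yl)-8α-H-labd-13-en-15-yl isobutyrate | C/C(=C\COC(=O)C(C)C)CC[C@H]1[C@@H](CB3C4CCCC3CCC4)CC[C@H]2C(C)(C)CCC[C@]12C
F7 | step 4 | (13E)-17-hydroxy-8α-H-labd-13-en-15-yl isobutyrate | C/C(=C\COC(=O)C(C)C)CC[C@H]1[C@@H](CO)CC[C@H]2C(C)(C)CCC[C@]12C
F8 | step 4 | (13E)-17-oxo-8α-H-labd-13-en-15-yl isobutyrate | C/C(=C\COC(=O)C(C)C)CC[C@H]1[C@@H](C=O)CC[C@H]2C(C)(C)CCC[C@]12C
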